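The route rests on cutting the sp2–sp3 bond between C5 of the 3,6-dihydro-2H-pyran ring and C1' of the homofarnesyl chain. The key step is a one-pot hydroboration/B-alkyl Suzuki–Miyaura coupling that joins the complete heterocycle to the complete C16 chain in one operation. It exploits two features. The ring alkene C4=C5 has a C5 that can carry iodine. The saturated C1'–C2' link beside the C3'=C4' alkene is the hydroboration retron of a terminal 1,3-diene. One precursor is an enantiopure 5-iodo-dihydropyran, made by 6-endo iodocyclisation of a β-allenol, with a 1-bromovinyl group on C2 as latent acrylic acid. The other is a farnesal-derived tetraene. No protecting group is needed.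

Key step: step 7

Remark on the chemistry: ring atoms are O1, C2 (stereocentre), C3, C4, C5 and C6. Chain carbons C1' to C13' are counted from the ring, and Cα is the vinylic carbon bound to C2. 2-Bromoacrolein is assumed to be made fresh because it does not store well.

Step 1
Reactants: 1 acrolein
Product: 3 2-bromoacrolein, via 2,3-dibromopropanal 2 (not isolated)
Conditions: Br2 (1.0 equiv), CH2Cl2, −78 to 0 °C; then Et3N (1.05 equiv), 0 °C
Reagents that add atoms: bromine, BrBr
Why: Bromination–dehydrobromination: Br2 adds across the alkene and Et3N then removes the acidic α-hydrogen of 2 with E1cB loss of the β-bromide, which is the standard entry to α-bromoenals.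

Step 2
Reactants: 3 2-bromoacrolein
Product: 5 (3R)-2-bromohex-1-en-5-yn-3-ol, via tributylstannyl ether 4 (not isolated)
Conditions: (R)-BINOL (20 mol%), Ti(OiPr)4 (20 mol%), 4 Å MS, allenylSnBu3 (1.3 equiv), CH2Cl2, −20 °C; aq NaHCO3
Reagents that add atoms: allenyltributylstannane, C=C=C[Sn](CCCC)(CCCC)CCCC
Why: Keck asymmetric propargylation: the (R)-BINOL–titanium Lewis acid binds the aldehyde and lets the allenylstannane attack in SE2' fashion on the Re face, which sets C2 as (R) (the sense known for aldehydes whose substituent outranks the new CH2 group) and should deliver the homopropargylic rather than the allenic alcohol.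

Step 3
Reactants: 5 (3R)-2-bromohex-1-en-5-yn-3-ol
Product: 7 (3R)-2-bromohepta-1,5,6-trien-3-ol, via propargylic amine 6 (not isolated)
Conditions: (CH2O)n (2.5 equiv), Cy2NH (1.8 equiv), CuI (0.5 equiv), 1,4-dioxane, reflux
Reagents that add atoms: formaldehyde (as paraformaldehyde), C=O
Why: Crabbé homologation: copper-mediated Mannich coupling of the terminal alkyne with formaldehyde and Cy2NH gives 6, which undergoes a 1,5-hydride shift with loss of the imine to the terminal allene and so adds C6, free homopropargylic alcohols being tolerated and C2 not being involved.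

Step 4
Reactants: 7 (3R)-2-bromohepta-1,5,6-trien-3-ol
Product: 8 (2R)-2-(1-bromoethenyl)-5-iodo-3,6-dihydro-2H-pyran
Conditions: NIS (1.1 equiv), Ph3PAuCl (5 mol%), AgBF4 (5 mol%), CH2Cl2, 0 °C to rt, dark
Reagents that add atoms: N-iodosuccinimide, O=C1CCC(=O)N1I
Why: Gold-catalysed cyclisation of a β-hydroxyallene in the presence of NIS, a known route to iodinated dihydropyrans: monovalent gold activates the terminal C5=C6 bond, O1 attacks C6 in the 6-endo mode (the 4-exo alternative at C4 is strained) and NIS turns the C5–Au bond into the C5–I bond, while the electron-poor bromoalkene stays inert and C2 keeps its configuration.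

Step 5
Reactants: 9 (2E,6E)-farnesol
Product: 10 (2E,6E)-farnesal
Conditions: MnO2 (15 equiv), CH2Cl2, rt
Reagents that add atoms: none
Why: Selective allylic alcohol oxidation with MnO2 stops at the enal and should leave the E-geometry of the conjugated alkene and the isolated alkenes untouched.

Step 6
Reactants: 10 (2E,6E)-farnesal
Product: 11 (3E,7E)-4,8,12-trimethyltrideca-1,3,7,11-tetraene
Conditions: Ph3PCH3Br (1.3 equiv), n-BuLi (1.25 equiv), THF, 0 °C; then 10, −78 °C to rt
Reagents that add atoms: methyltriphenylphosphonium bromide, C[P+](c1ccccc1)(c1ccccc1)c1ccccc1.[Br-]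
Why: Wittig methylenation with the non-stabilised ylide converts the enal into the terminal 1,3-diene without touching the E-alkenes.

Step 7
Reactants: 11 (3E,7E)-4,8,12-trimethyltrideca-1,3,7,11-tetraene; 8 (2R)-2-(1-bromoethenyl)-5-iodo-3,6-dihydro-2H-pyran
Product: 13 (2R)-2-(1-bromoethenyl)-5-[(3E,7E)-4,8,12-trimethyltrideca-3,7,11-trien-1-yl]-3,6-dihydro-2H-pyran, via B-homofarnesyl-9-BBN 12 (not isolated)
Conditions: 11 (1.3 equiv), 9-BBN (1.25 equiv), THF, 0 °C to rt; then aq Cs2CO3 (3 equiv), 8 (1.0 equiv), PdCl2(dppf) (5 mol%), AsPh3 (5 mol%), DMF, rt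
Reagents that add atoms: none
Why: 9-BBN adds syn and anti-Markovnikov to the only monosubstituted alkene of 11, the three trisubstituted alkenes being far slower, so 12 carries boron on C1' and keeps the E-geometry at C3'=C4' and C7'=C8'. Zerovalent palladium then inserts into the C5–I bond of 8, the base-activated borate hands its primary alkyl group to palladium with retention, and reductive elimination forges C5–C1'; this is the B-alkyl Suzuki–Miyaura coupling, well known for cyclic and acyclic alkenyl iodides. No ring is closed and no stereocentre is created; C2 is remote from the reacting centre and is not touched by the mild base. The step needs site selectivity between two alkenyl halides, which the substrate secures because the C5–I bond adds to palladium at room temperature whereas the hindered C(Br)=CH2 group needs heating. β-Hydride elimination of the alkylpalladium species is held back by the wide bite angle of dppf, and β-alkoxide loss from the C5–Pd species is ruled out because it would give a six-membered cyclic allene. Residual 9-BBN is destroyed by the aqueous base before 8 is added, so the alkenes of 8 are not hydroborated.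

Step 8
Reactants: 13 (2R)-2-(1-bromoethenyl)-5-[(3E,7E)-4,8,12-trimethyltrideca-3,7,11-trien-1-yl]-3,6-dihydro-2H-pyran
Product: 16 2-{(2R)-5-[(3E,7E)-4,8,12-trimethyltrideca-3,7,11-trien-1-yl]-3,6-dihydro-2H-pyran-2-yl}prop-2-enoic acid, via vinyllithium 14 (not isolated), via lithium carboxylate 15 (not isolated)
Conditions: t-BuLi (2.1 equiv), Et2O, −78 °C, 10 min; excess dry CO2, −78 to 0 °C; 1 M HCl to pH 3
Reagents that add atoms: carbon dioxide, O=C=O
Why: Bromine–lithium exchange with two equivalents of t-BuLi is faster at −78 °C than any deprotonation and gives vinyllithium 14, which is trapped by CO2 (carboxylation of an organolithium) to 15 and protonated to the acid, C2 being untouched.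

Compound list
1 | acrolein | C=CC=O | starting material
2 | 2,3-dibromopropanal (racemic, not isolated) | O=CC(Br)CBr | intermediate
3 | 2-bromoacrolein (2-bromoprop-2-enal) | C=C(Br)C=O | intermediate
4 | tributylstannyl ether of 5 (not isolated) | C=C(Br)[C@H](O[Sn](CCCC)(CCCC)CCCC)CC#C | intermediate
5 | (3R)-2-bromohex-1-en-5-yn-3-ol | C=C(Br)[C@H](O)CC#C | intermediate
6 | (3R)-2-bromo-7-(dicyclohexylamino)hept-1-en-5-yn-3-ol (not isolated) | C=C(Br)[C@H](O)CC#CCN(C1CCCCC1)C1CCCCC1 | intermediate
7 | (3R)-2-bromohepta-1,5,6-trien-3-ol | C=C(Br)[C@H](O)CC=C=C | intermediate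
8 | (2R)-2-(1-bromoethenyl)-5-iodo-3,6-dihydro-2H-pyran | C=C(Br)[C@H]1CC=C(I)CO1 | intermediate
9 | (2E,6E)-farnesol | OC/C=C(\C)CC/C=C(\C)CCC=C(C)C | starting material
10 | (2E,6E)-farnesal | O=C/C=C(\C)CC/C=C(\C)CCC=C(C)C | intermediate
11 | (3E,7E)-4,8,12-trimethyltrideca-1,3,7,11-tetraene | C=C/C=C(\C)CC/C=C(\C)CCC=C(C)C | intermediate
12 | 9-[(3E,7E)-4,8,12-trimethyltrideca-3,7,11-trien-1-yl]-9-borabicyclo[3.3.1]nonane (not isolated) | B1(CC/C=C(\C)CC/C=C(\C)CCC=C(C)C)C2CCCC1CCC2 | intermediate
13 | (2R)-2-(1-bromoethenyl)-5-[(3E,7E)-4,8,12-trimethyltrideca-3,7,11-trien-1-yl]-3,6-dihydro-2H-pyran | C=C(Br)[C@H]1CC=C(CC/C=C(\C)CC/C=C(\C)CCC=C(C)C)CO1 | intermediate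
14 | vinyllithium from 13 (not isolated) | C=C([Li])[C@H]1CC=C(CC/C=C(\C)CC/C=C(\C)CCC=C(C)C)CO1 | intermediate
15 | lithium salt of 16 (not isolated) | C=C(C(=O)[O-])[C@H]1CC=C(CC/C=C(\C)CC/C=C(\C)CCC=C(C)C)CO1.[Li+] | intermediate
16 | 2-{(2R)-5-[(3E,7E)-4,8,12-trimethyltrideca-3,7,11-trien-1-yl]-3,6-dihydro-2H-pyran-2-yl}prop-2-enoic acid | C=C(C(=O)O)[C@H]1CC=C(CC/C=C(\C)CC/C=C(\C)CCC=C(C)C)CO1 | target

Total step count: 8. Longest linear sequence: 6 (steps 1, 2, 3, 4, 7, 8).

Steps most likely to fail

Step 4. The allene may be iodinated without ring closure, or O1 may attack the wrong allene carbon.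
- The fallback builds the ring by metathesis after the coupling. It sets out from 3 and comes back at 13.
- The same (R)-BINOL/Ti(OiPr)4 catalyst with allyltributylstannane (Keck allylation) should give (3R)-2-bromohexa-1,5-dien-3-ol F1.
- Commercial propargyl alcohol would be hydroiodinated (NaI, TMSCl, H2O, MeCN) to 2-iodoprop-2-en-1-ol F2 and mesylated (MsCl, Et3N) to 2-iodoprop-2-en-1-yl methanesulfonate F3.
- Williamson etherification of F1 with F3 (NaH, THF/DMF) should give the 2-iodoallyl ether F4.
- The C–I bond of F4 would be coupled with borane 12 under the conditions of step 7 to give the acyclic 1,1-disubstituted alkene F5.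
- Ring-closing metathesis (second-generation Grubbs catalyst, CH2Cl2, 40 °C) between the allyl group and the 1,1-disubstituted alkene closes C4=C5 and gives 13.

Step 7. The conjugated diene may be over-hydroborated, or boron-to-palladium transfer may be slow, so that reduction of the C5–I bond or insertion into the C–Br bond competes.
- The fallback replaces the in-situ borane by a purified alkyl iodide and a base-free organozinc coupling. It sets out from 12 and comes back at 13.
- Oxidation of 12 (NaOH, H2O2) should give (3E,7E)-homofarnesol F6, which can be freed of regioisomers by chromatography.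
- An Appel reaction (I2, PPh3, imidazole) gives homofarnesyl iodide F7.
- Zinc insertion (Zn dust, LiCl, THF) gives homofarnesylzinc iodide F8.
- Negishi coupling of F8 with 8 (Pd(PPh3)4, THF, rt) should give 13.

Step 8. The ring alkoxide may undergo β-elimination from the vinyllithium. Alternatively, deprotonation at the allylic ether positions C2 and C6 may compete and be followed by Wittig rearrangement.
- The fallback avoids organolithiums. It sets out from 13 and comes back at 16.
- Palladium-catalysed methoxycarbonylation of the alkenyl bromide (Pd(OAc)2, PPh3, CO 1 atm, MeOH, Et3N, DMF, 60 °C) should give the methyl ester F9.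
- Saponification (LiOH, THF/H2O, rt, then dilute acid) gives 16.

Further compounds
F1 | step 4 | (3R)-2-bromohexa-1,5-dien-3-ol | C=C(Br)[C@H](O)CC=C
F2 | step 4 | 2-iodoprop-2-en-1-ol | C=C(I)CO
F3 | step 4 | 2-iodoprop-2-en-1-yl methanesulfonate | C=C(I)COS(C)(=O)=O
F4 | step 4 | (3R)-2-bromo-3-[(2-iodoprop-2-en-1-yl)oxy]hexa-1,5-diene | C=C(Br)[C@H](OCC(I)=C)CC=C
F5 | step 4 | (3R)-2-bromo-3-{[(5E,9E)-6,10,14-trimethyl-2-methylidenepentadeca-5,9,13-trien-1-yl]oxy}hexa-1,5-diene | C=C(Br)[C@H](OCC(=C)CC/C=C(\C)CC/C=C(\C)CCC=C(C)C)CC=C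
F6 | step 7 | (3E,7E)-4,8,12-trimethyltrideca-3,7,11-trien-1-ol (homofarnesol) | OCC/C=C(\C)CC/C=C(\C)CCC=C(C)C
F7 | step 7 | (6E,10E)-13-iodo-2,6,10-trimethyltrideca-2,6,10-triene (homofarnesyl iodide) | ICC/C=C(\C)CC/C=C(\C)CCC=C(C)C
F8 | step 7 | (3E,7E)-homofarnesylzinc iodide | I[Zn]CC/C=C(\C)CC/C=C(\C)CCC=C(C)C
F9 | step 8 | methyl 2-{(2R)-5-[(3E,7E)-4,8,12-trimethyltrideca-3,7,11-trien-1-yl]-3,6-dihydro-2H-pyran-2-yl}prop-2-enoate | C=C(C(=O)OC)[C@H]1CC=C(CC/C=C(\C)CC/C=C(\C)CCC=C(C)C)CO1
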